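**Retrosynthetic overview**
1. Target 32 ← fluoride and hydroxide deprotection ← Wittig methylenation at C8 ← Horner–Wadsworth–Emmons olefination at C13 ← cis-fused diketone 28.
2. Feature used: the exocyclic C8=C17 methylene of ring B is a masked C8 ketone. C10 (angular CH3-20) and C9 (side chain from C11) are its β and α carbons, so C10–C20 and C9–C11 are made together across the C9=C10 enone of octalone 21 with Me2CuLi and 3-(trimethylsilyl)but-3-en-2-one 25.
3. Octalone 21 ← Birch reduction, hydrolysis and conjugation of anisole-type tetralin 16; ring B is the former aromatic ring and C5 is set by equilibration.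
4. Tetralin 16 ← Mitsunobu inversion at C2 of bridged lactone 12 ← Friedel–Crafts acylation closing ring A (C1–C10) on lactone acid 9 ← trans-methylation of aryl lactone 5 ← 4-methoxyphenylacetic acid 1 + (S)-glycidyl trityl ether 2.
5. Ring order: aromatic ring (future ring B) present in 1; γ-lactone (temporary, steps 1–6); ring A in step 5; ring B dearomatised in step 10; no ring is formed in the key step.

Key step: step 15

Remark: labdane numbering is used for the bicyclic compounds. The target SMILES corresponds to the cis-fused (2S,4R,5S,9S,10R) isomer, with H-5, CH3-20, the C9 chain, the C4 methyl and the C2 hydroxyl on one face. The C4 carboxyl is carried as a fluoride-labile SEM ester, because an axial neopentyl methyl ester could not be saponified late under conditions the diene system tolerates.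

**Step 1**
Reactants: 1 4-methoxyphenylacetic acid; 2 (S)-glycidyl trityl ether [(2S)-2-[(triphenylmethoxy)methyl]oxirane]
Product: 5 (5S)-3-(4-methoxyphenyl)-5-[(triphenylmethoxy)methyl]oxolan-2-one (both C3 epimers), via dilithium enediolate 3 (not isolated), via hydroxy acid 4 (not isolated)
Conditions: LiN(i-Pr)2 (2.2 equiv), THF, −78 to 0 °C; 2, 0 to 40 °C; AcOH (2.5 equiv); crude in PhMe, PPTS (cat.), 60 °C
Reagents that add atoms: none
Why: The carboxylic acid dianion opens the monosubstituted epoxide at its CH2 terminus (SN2 alkylation of an enediolate) and the γ-hydroxy acid lactonises under mild acid catalysis, so the untouched epoxide carbon becomes C2 with its configuration retained.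

**Step 2**
Reactants: 5
Product: 7 (3R,5S)-3-(4-methoxyphenyl)-3-methyl-5-[(triphenylmethoxy)methyl]oxolan-2-one (aryl cis to the CH2OCPh3 group), via lithium enolate 6 (not isolated)
Conditions: LiN(i-Pr)2 (1.1 equiv), THF, −78 °C; MeI, −78 to −40 °C
Reagents that add atoms: iodomethane, CI
Why: Enolate alkylation of a planar α-aryl γ-butyrolactone enolate, in which iodomethane should approach anti to the bulky C5 trityloxymethyl group, sets the quaternary centre (future C4) with methyl trans and aryl cis to that group.

**Step 3**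
Reactants: 7
Product: 8 (3R,5S)-5-(hydroxymethyl)-3-(4-methoxyphenyl)-3-methyloxolan-2-one
Conditions: TsOH·H2O (cat.), MeOH/CH2Cl2, rt
Reagents that add atoms: none
Why: Acid-catalysed solvolysis of the trityl ether (SN1 at the trityl carbon) frees the primary alcohol, and the γ-lactone is the stable form under these conditions.

**Step 4**
Reactants: 8
Product: 9 (2S,4R)-4-(4-methoxyphenyl)-4-methyl-5-oxooxolane-2-carboxylic acid
Conditions: TEMPO (cat.), PhI(OAc)2 (2.2 equiv), MeCN/H2O, rt
Reagents that add atoms: water, O
Why: Oxoammonium-mediated oxidation of the primary alcohol through the aldehyde hydrate gives the acid without touching the anisole ring or the lactone and without enolising C2.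

**Step 5**
Reactants: 9
Product: 11 (1R,3S)-3-hydroxy-6-methoxy-1-methyl-4-oxo-1,2,3,4-tetrahydronaphthalene-1-carboxylic acid 1,3-lactone (bridged keto lactone), via acid chloride 10 (not isolated)
Conditions: (COCl)2, DMF (cat.), CH2Cl2, 0 °C to rt; evaporate; AlCl3 (2.5 equiv), CH2Cl2 (high dilution), 0 °C to rt
Reagents that add atoms: none
Why: Intramolecular Friedel–Crafts acylation closes ring A (C1–C10) at the only carbon the acylium ion can reach, ortho to the quaternary carbon and meta to OMe as in the standard cyclisation of 4-(4-methoxyphenyl)butanoic acid to 7-methoxy-1-tetralone; the cis aryl/acyl relation from step 2 permits closure and the bridgehead C2 cannot epimerise.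

**Step 6**
Reactants: 11
Product: 12 (1R,3R)-3-hydroxy-6-methoxy-1-methyl-1,2,3,4-tetrahydronaphthalene-1-carboxylic acid 1,3-lactone (bridged lactone)
Conditions: H2 (4 atm), Pd/C (10% palladium on carbon), AcOH, HClO4 (cat.), 40 °C
Reagents that add atoms: none
Why: Catalytic hydrogenolysis reduces the aryl ketone to the benzylic methylene via the benzylic alcohol, while the homobenzylic lactone C–O bond and the anisole ring are inert.

**Step 7**
Reactants: 12
Product: 14 methyl (1R,3R)-3-hydroxy-6-methoxy-1-methyl-1,2,3,4-tetrahydronaphthalene-1-carboxylate (OH cis to CO2Me), via potassium carboxylate 13 (not isolated)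
Conditions: KOH (1.05 equiv), MeOH/H2O, rt; evaporate to dryness; MeI, DMF, rt
Reagents that add atoms: potassium hydroxide, [K+].[OH-]; iodomethane, CI
Why: Saponification of the bridged lactone and SN2 O-methylation of the carboxylate give the hydroxy ester without an acidic stage in which the cis-1,3-hydroxy acid could re-lactonise.

**Step 8**
Reactants: 14
Product: 15 methyl (1R,3S)-6-methoxy-1-methyl-3-[(4-nitrobenzoyl)oxy]-1,2,3,4-tetrahydronaphthalene-1-carboxylate
Conditions: 4-nitrobenzoic acid, PPh3, DIAD, THF, 0 °C to rt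
Reagents that add atoms: 4-nitrobenzoic acid, O=C(O)c1ccc(cc1)[N+](=O)[O-]
Why: Mitsunobu reaction, in which SN2 displacement of the alkoxyphosphonium group by 4-nitrobenzoate inverts C2 and places its oxygen cis to the C4 methyl as the target requires.

**Step 9**
Reactants: 15
Product: 16 (1R,3S)-3-hydroxy-6-methoxy-1-methyl-1,2,3,4-tetrahydronaphthalene-1-carboxylic acid (OH cis to CH3)
Conditions: KOH (excess), MeOH/H2O, 80 °C; then 2 M HCl to pH 2
Reagents that add atoms: potassium hydroxide, [K+].[OH-]
Why: Saponification cleaves both esters by acyl–oxygen fission, so C2 keeps its inverted configuration, and the trans-1,3-hydroxy acid cannot lactonise on acidification.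

**Step 10**
Reactants: 16
Product: 19 (1R,3S,8aS)-3-hydroxy-1-methyl-6-oxo-1,2,3,4,6,7,8,8a-octahydronaphthalene-1-carboxylic acid, via dihydroanisole 17 (not isolated), via unconjugated enone 18 (not isolated)
Conditions: Li (10 equiv), NH3(l)/THF, t-BuOH, −78 to −33 °C; NH4Cl; evaporate; 2 M HCl, THF, rt
Reagents that add atoms: water, O
Why: Birch reduction of the 3,4-dialkylanisole ring gives the 2,5-dihydroanisole, and acid hydrolysis of the enol ether with conjugation of the β,γ-enone delivers the C8 enone while C5 equilibrates through the dienol to the epimer whose ring A chair holds the C2 hydroxyl and C4 methyl equatorial (H-5 cis to both).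

**Step 11**
Reactants: 19
Product: 20 [2-(trimethylsilyl)ethoxy]methyl (1R,3S,8aS)-3-hydroxy-1-methyl-6-oxo-1,2,3,4,6,7,8,8a-octahydronaphthalene-1-carboxylate
Conditions: SEMCl (1.1 equiv), i-Pr2NEt, CH2Cl2, 0 °C
Reagents that add atoms: 2-(trimethylsilyl)ethoxymethyl chloride, C[Si](C)(C)CCOCCl
Why: SN2 O-alkylation of the carboxylate by the chloromethyl ether is much faster than etherification of the secondary alcohol and gives an ester that fluoride can remove however hindered its carbonyl is.

**Step 12**
Reactants: 20
Product: 21 [2-(trimethylsilyl)ethoxy]methyl (1R,3S,8aS)-3-[(tert-butyldimethylsilyl)oxy]-1-methyl-6-oxo-1,2,3,4,6,7,8,8a-octahydronaphthalene-1-carboxylate (octalone precursor)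
Conditions: TBSCl, imidazole, DMF, rt
Reagents that add atoms: tert-butyldimethylsilyl chloride, CC(C)(C)[Si](C)(C)Cl
Why: Standard silylation of an equatorial secondary alcohol under non-enolising conditions masks the hydroxyl against the cuprate and the later ylides.

**Step 13**
Reactants: 22 (1-bromoethenyl)trimethylsilane
Product: 24 3-(trimethylsilyl)but-3-en-2-ol (racemic), via Grignard reagent 23 (not isolated)
Conditions: Mg, THF, reflux; MeCHO, 0 °C; aq. NH4Cl
Reagents that add atoms: acetaldehyde, CC=O
Why: Grignard formation from the α-silyl vinyl bromide and 1,2-addition to acetaldehyde is the standard preparation of this allylic alcohol.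

**Step 14**
Reactants: 24
Product: 25 3-(trimethylsilyl)but-3-en-2-one
Conditions: CrO3, H2SO4, H2O, acetone, 0 °C
Reagents that add atoms: none
Why: Jones oxidation of the secondary allylic alcohol gives the α-silyl enone, whose vinylsilane survives the brief cold acidic oxidation.

**Step 15 (key step)**
Reactants: 21; 25
Product: 28 [2-(trimethylsilyl)ethoxy]methyl (1R,3S,4aS,5R,8aS)-3-[(tert-butyldimethylsilyl)oxy]-1,4a-dimethyl-6-oxo-5-(3-oxobutyl)decahydronaphthalene-1-carboxylate (cis-fused), via lithium enolate 26 (not isolated), via silyl diketone 27 (not isolated)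
Conditions: Me2CuLi (1.5 equiv, from MeLi and CuI, Et2O, 0 °C); 21, Et2O, −78 to 0 °C; 25 (1.5 equiv), −78 to −30 °C; aq. NH4Cl; crude in MeOH, NaOMe (0.3 equiv), 0 °C to rt
Reagents that add atoms: lithium dimethylcuprate, [Li+].C[Cu-]C
Why: The cuprate forms a π complex with the C9=C10 bond of the ring B enone, oxidative addition gives a C10 species of trivalent copper and reductive elimination makes C10–C20, leaving the regiodefined C8 lithium enolate 26; this adds through C9 to silyl enone 25 (Michael addition), whose silicon stabilises the new α-carbanion and keeps the acceptor from polymerising, and methoxide then removes silicon from 27 and equilibrates C9. The closest known reaction type is conjugate methylation of bicyclic octalones to cis-fused angular-methyl decalones combined with capture of the cuprate-derived enolate by an α-silyl vinyl ketone. No ring is closed; the step forms two skeletal bonds (C10–C20, C9–C11) and two stereocentres on the existing bicycle. C10 is controlled by antiparallel attack (axial to ring B) on the face of H-5, which places the methyl equatorial on ring A and gives the cis fusion, whereas the opposite face would make the methyl axial on both rings and syn-axial to the C4 ester. C9 is controlled thermodynamically: next to the C8 ketone it epimerises to the isomer with the 3-oxobutyl chain equatorial on ring B and cis to CH3-20, because the axial alternative clashes with the C5–C4 bond. The step needs 1,4- over 1,2-addition and C-alkylation at C9 only, which the soft cuprate, the fully substituted C10 and the α-silyl acceptor provide, and the hindered SEM ester and silyl ether are inert to the cuprate.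

**Step 16**
Reactants: 28
Product: 29 [2-(trimethylsilyl)ethoxy]methyl (1R,3S,4aS,5R,8aS)-3-[(tert-butyldimethylsilyl)oxy]-5-[(3E)-5-methoxy-3-methyl-5-oxopent-3-en-1-yl]-1,4a-dimethyl-6-oxodecahydronaphthalene-1-carboxylate
Conditions: (MeO)2P(O)CH2CO2Me, NaH, THF, 0 °C to rt
Reagents that add atoms: trimethyl phosphonoacetate, COC(=O)CP(=O)(OC)OC
Why: Horner–Wadsworth–Emmons olefination, in which the stabilised phosphonate anion should attack only the unhindered methyl ketone (the C8 ketone sits between tertiary C9 and quaternary C10) and favour the E enoate, the minor Z isomer being removable by chromatography.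

**Step 17**
Reactants: 29
Product: 30 [2-(trimethylsilyl)ethoxy]methyl (1R,3S,4aR,5S,8aS)-3-[(tert-butyldimethylsilyl)oxy]-5-[(3E)-5-methoxy-3-methyl-5-oxopent-3-en-1-yl]-1,4a-dimethyl-6-methylidenedecahydronaphthalene-1-carboxylate
Conditions: Ph3PCH3Br, NaN(SiMe3)2, THF, 0 °C; then 29, rt to 50 °C
Reagents that add atoms: methyltriphenylphosphonium bromide, C[P+](c1ccccc1)(c1ccccc1)c1ccccc1.[Br-]
Why: Wittig methylenation of the remaining C8 ketone with the non-stabilised ylide is the usual way to install the C8 exocyclic methylene of labdanes, with C9 already in its stable configuration and the esters untouched.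

**Step 18**
Reactants: 30
Product: 31 (1R,3S,4aR,5S,8aS)-3-hydroxy-5-[(3E)-5-methoxy-3-methyl-5-oxopent-3-en-1-yl]-1,4a-dimethyl-6-methylidenedecahydronaphthalene-1-carboxylic acid
Conditions: TBAF (5 equiv), THF, rt to 40 °C; aq. NH4Cl
Reagents that add atoms: none
Why: Fluoride attacks silicon in both protecting groups, cleaving the silyl ether and fragmenting the SEM ester, so the hindered C4 carboxyl is freed without attack at its carbonyl.

**Step 19**
Reactants: 31
Product: 32 (1R,3S,4aR,5S,8aS)-5-[(3E)-4-carboxy-3-methylbut-3-en-1-yl]-3-hydroxy-1,4a-dimethyl-6-methylidenedecahydronaphthalene-1-carboxylic acid (target)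
Conditions: LiOH·H2O, THF/MeOH/H2O, rt to 40 °C; then 1 M HCl to pH 3, 0 °C
Reagents that add atoms: lithium hydroxide, [Li+].[OH-]
Why: Saponification of the unhindered conjugated methyl ester under mild base, which should not move either double bond, gives the diacid target.

**Compound list**
1 | 4-methoxyphenylacetic acid | COc1ccc(CC(=O)O)cc1 | starting material
2 | (S)-glycidyl trityl ether | C(OC(c1ccccc1)(c1ccccc1)c1ccccc1)[C@@H]1CO1 | starting material
3 | dilithium enediolate of 1 | [Li+].[Li+].COc1ccc(C=C([O-])[O-])cc1 | intermediate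
4 | (4S)-4-hydroxy-2-(4-methoxyphenyl)-5-(triphenylmethoxy)pentanoic acid (both C2 epimers) | C(OC(c1ccccc1)(c1ccccc1)c1ccccc1)[C@@H](O)CC(c1ccc(OC)cc1)C(=O)O | intermediate
5 | (5S)-3-(4-methoxyphenyl)-5-[(triphenylmethoxy)methyl]oxolan-2-one (both C3 epimers) | C(OC(c1ccccc1)(c1ccccc1)c1ccccc1)[C@@H]1CC(c2ccc(OC)cc2)C(=O)O1 | intermediate
6 | lithium enolate of 5 | [Li+].C(OC(c1ccccc1)(c1ccccc1)c1ccccc1)[C@@H]1CC(c2ccc(OC)cc2)=C([O-])O1 | intermediate
7 | (3R,5S)-3-(4-methoxyphenyl)-3-methyl-5-[(triphenylmethoxy)methyl]oxolan-2-one | C(OC(c1ccccc1)(c1ccccc1)c1ccccc1)[C@@H]1C[C@](C)(c2ccc(OC)cc2)C(=O)O1 | intermediate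
8 | (3R,5S)-5-(hydroxymethyl)-3-(4-methoxyphenyl)-3-methyloxolan-2-one | OC[C@@H]1C[C@](C)(c2ccc(OC)cc2)C(=O)O1 | intermediate
9 | (2S,4R)-4-(4-methoxyphenyl)-4-methyl-5-oxooxolane-2-carboxylic acid | OC(=O)[C@@H]1C[C@](C)(c2ccc(OC)cc2)C(=O)O1 | intermediate
10 | (2S,4R)-4-(4-methoxyphenyl)-4-methyl-5-oxooxolane-2-carbonyl chloride | ClC(=O)[C@@H]1C[C@](C)(c2ccc(OC)cc2)C(=O)O1 | intermediate
11 | (1R,3S)-3-hydroxy-6-methoxy-1-methyl-4-oxo-1,2,3,4-tetrahydronaphthalene-1-carboxylic acid 1,3-lactone | COc1ccc2c(c1)C(=O)[C@@H]1C[C@@]2(C)C(=O)O1 | intermediate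
12 | (1R,3R)-3-hydroxy-6-methoxy-1-methyl-1,2,3,4-tetrahydronaphthalene-1-carboxylic acid 1,3-lactone | COc1ccc2c(c1)C[C@@H]1C[C@@]2(C)C(=O)O1 | intermediate
13 | potassium (1R,3R)-3-hydroxy-6-methoxy-1-methyl-1,2,3,4-tetrahydronaphthalene-1-carboxylate | [K+].COc1ccc2c(c1)C[C@@H](O)C[C@@]2(C)C(=O)[O-] | intermediate
14 | methyl (1R,3R)-3-hydroxy-6-methoxy-1-methyl-1,2,3,4-tetrahydronaphthalene-1-carboxylate | COc1ccc2c(c1)C[C@@H](O)C[C@@]2(C)C(=O)OC | intermediate
15 | methyl (1R,3S)-6-methoxy-1-methyl-3-[(4-nitrobenzoyl)oxy]-1,2,3,4-tetrahydronaphthalene-1-carboxylate | COc1ccc2c(c1)C[C@H](OC(=O)c1ccc(cc1)[N+](=O)[O-])C[C@@]2(C)C(=O)OC | intermediate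
16 | (1R,3S)-3-hydroxy-6-methoxy-1-methyl-1,2,3,4-tetrahydronaphthalene-1-carboxylic acid | COc1ccc2c(c1)C[C@H](O)C[C@@]2(C)C(=O)O | intermediate
17 | (1R,3S)-3-hydroxy-6-methoxy-1-methyl-1,2,3,4,5,8-hexahydronaphthalene-1-carboxylic acid | COC1=CCC2=C(C1)C[C@H](O)C[C@@]2(C)C(=O)O | intermediate
18 | (1R,3S)-3-hydroxy-1-methyl-6-oxo-1,2,3,4,5,6,7,8-octahydronaphthalene-1-carboxylic acid | O=C1CCC2=C(C1)C[C@H](O)C[C@@]2(C)C(=O)O | intermediate
19 | (1R,3S,8aS)-3-hydroxy-1-methyl-6-oxo-1,2,3,4,6,7,8,8a-octahydronaphthalene-1-carboxylic acid | O=C1CC[C@H]2C(=C1)C[C@H](O)C[C@@]2(C)C(=O)O | intermediate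
20 | SEM ester of 19 | O=C1CC[C@H]2C(=C1)C[C@H](O)C[C@@]2(C)C(=O)OCOCC[Si](C)(C)C | intermediate
21 | SEM ester TBS ether octalone (key-step precursor) | O=C1CC[C@H]2C(=C1)C[C@H](O[Si](C)(C)C(C)(C)C)C[C@@]2(C)C(=O)OCOCC[Si](C)(C)C | intermediate
22 | (1-bromoethenyl)trimethylsilane | C=C(Br)[Si](C)(C)C | starting material
23 | [1-(trimethylsilyl)ethenyl]magnesium bromide | C=C([Mg]Br)[Si](C)(C)C | intermediate
24 | 3-(trimethylsilyl)but-3-en-2-ol (racemic) | CC(O)C(=C)[Si](C)(C)C | intermediate
25 | 3-(trimethylsilyl)but-3-en-2-one | CC(=O)C(=C)[Si](C)(C)C | intermediate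
26 | lithium C8 enolate (C8=C9) of the cis-fused 10-methyl decalone | [Li+].[O-]C=1CC[C@H]2[C@](C)(C[C@H](O[Si](C)(C)C(C)(C)C)C[C@@]2(C)C(=O)OCOCC[Si](C)(C)C)C=1 | intermediate
27 | C9 adduct bearing a 3-oxo-2-(trimethylsilyl)butyl chain (epimers at C9 and C12) | O=C1CC[C@H]2[C@](C)(C[C@H](O[Si](C)(C)C(C)(C)C)C[C@@]2(C)C(=O)OCOCC[Si](C)(C)C)C1CC([Si](C)(C)C)C(C)=O | intermediate
28 | cis-fused C8 ketone with angular methyl and 3-oxobutyl chain (key-step product) | O=C1CC[C@H]2[C@](C)(C[C@H](O[Si](C)(C)C(C)(C)C)C[C@@]2(C)C(=O)OCOCC[Si](C)(C)C)[C@H]1CCC(C)=O | intermediate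
29 | C8 ketone (E)-enoate | O=C1CC[C@H]2[C@](C)(C[C@H](O[Si](C)(C)C(C)(C)C)C[C@@]2(C)C(=O)OCOCC[Si](C)(C)C)[C@H]1CC/C(C)=C/C(=O)OC | intermediate
30 | protected 8(17),13E-diene | C=C1CC[C@H]2[C@](C)(C[C@H](O[Si](C)(C)C(C)(C)C)C[C@@]2(C)C(=O)OCOCC[Si](C)(C)C)[C@H]1CC/C(C)=C/C(=O)OC | intermediate
31 | C2 alcohol, C19 acid, C15 methyl ester | C=C1CC[C@H]2[C@](C)(C[C@H](O)C[C@@]2(C)C(=O)O)[C@H]1CC/C(C)=C/C(=O)OC | intermediate
32 | CNP0086784.2, (2S,4R,5S,9S,10R) in labdane numbering | C=C1CC[C@H]2[C@](C)(C[C@H](O)C[C@@]2(C)C(=O)O)[C@H]1CC/C(C)=C/C(=O)O | target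

**Step count**
Total: 19 steps. Longest linear sequence: 17 steps (steps 1–12 and 15–19); the reagent branch (steps 13–14) is 2 steps.

**Steps most likely to fail**

Step 15. The enolate 26 may exchange protons with the acceptor or with the adduct and lose its regiochemistry, the silyl enone may oligomerise, the cuprate may attack part of the material from the face opposite H-5, and the 1,5-diketone may undergo aldol closure during the methoxide treatment. The fallback sets out from 21 and separates the two bond formations. Me2CuLi with Me3SiCl at −78 °C would give the isolable trimethylsilyl enol ether of the cis-fused 10-methyl decalone F1. A Mukaiyama–Michael addition of F1 to but-3-en-2-one (BF3·OEt2, i-PrOH, CH2Cl2, −78 °C), followed by a short NaOMe/MeOH equilibration of C9, would rejoin the route at 28.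

Step 5. Acylation at a position meta to the methoxy group to give a bridged product may be slow, so that loss of CO from the α-acyloxy acylium ion or ether cleavage by AlCl3 competes. The fallback sets out from alcohol 8 and forms the C1–C10 bond by a radical instead of a cation. Appel-type iodination (PPh3, I2, imidazole) would give (3R,5S)-5-(iodomethyl)-3-(4-methoxyphenyl)-3-methyloxolan-2-one F2. Peroxide-mediated oxidative radical cyclisation of F2 (dilauroyl peroxide, 1,2-dichloroethane, reflux) is a homolytic aromatic substitution that does not depend on the electronic bias of the ring; it would give the bridged lactone directly and rejoin the route at 12.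

Step 8. The activated alcohol may undergo E2 elimination toward the benzylic C1 to give a 1,2-dihydronaphthalene, and SN2 attack may be slowed by the neighbouring quaternary centre. The fallback sets out from 14 and replaces substitution by oxidation and reduction. Dess–Martin oxidation would give methyl (1R)-6-methoxy-1-methyl-3-oxo-1,2,3,4-tetrahydronaphthalene-1-carboxylate F3. A ketoreductase selected by screening for the (3S) alcohol (NADPH recycled with i-PrOH) would then give methyl (1R,3S)-3-hydroxy-6-methoxy-1-methyl-1,2,3,4-tetrahydronaphthalene-1-carboxylate F4. Saponification as in step 9 would rejoin the route at 16.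

**Further compounds**
F1 | step 15 | [2-(trimethylsilyl)ethoxy]methyl (1R,3S,4aS,8aS)-3-[(tert-butyldimethylsilyl)oxy]-1,4a-dimethyl-6-[(trimethylsilyl)oxy]-1,2,3,4,4a,7,8,8a-octahydronaphthalene-1-carboxylate | C[Si](C)(C)OC=1CC[C@H]2[C@](C)(C[C@H](O[Si](C)(C)C(C)(C)C)C[C@@]2(C)C(=O)OCOCC[Si](C)(C)C)C=1
F2 | step 5 | (3R,5S)-5-(iodomethyl)-3-(4-methoxyphenyl)-3-methyloxolan-2-one | IC[C@@H]1C[C@](C)(c2ccc(OC)cc2)C(=O)O1
F3 | step 8 | methyl (1R)-6-methoxy-1-methyl-3-oxo-1,2,3,4-tetrahydronaphthalene-1-carboxylate | COc1ccc2c(c1)CC(=O)C[C@@]2(C)C(=O)OC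
F4 | step 8 | methyl (1R,3S)-3-hydroxy-6-methoxy-1-methyl-1,2,3,4-tetrahydronaphthalene-1-carboxylate | COc1ccc2c(c1)C[C@H](O)C[C@@]2(C)C(=O)OC
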